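Watch the ligand clock.

common to all: starting complex 23 mM (in portions, 4)
- dawn: incoming ligand 23 mM; run made earlier; portions every 10 min
- autumn: incoming ligand 75 mM; run made earlier; portions every 10 min
- cedar: incoming ligand 20.0 mM; the portions of starting complex follow each other after 10 min, the first at the start; time 1.0 h
- oak: incoming ligand 40.0 mM; the portions of starting complex follow each other after 10 min, the first at the start; time 1.0 h
- maple: incoming ligand 80.0 mM; the portions of starting complex follow each other after 10 min, the first at the start; time 1.0 h
- larch: incoming ligand 150 mM; the portions of starting complex follow each other after 10 min, the first at the start; time 1.0 h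
- ash: incoming ligand 300 mM; the portions of starting complex follow each other after 10 min, the first at the start; time 1.0 h

| run | time / min | complex with one exchanged / % |
|---|---|---|
| dawn | 12.0 | 3.4 |
| dawn | 25.0 | 11.2 |
| dawn | 40.0 | 19.4 |
| dawn | 50.0 | 22.8 |
| dawn | 60.0 | 25.6 |
| autumn | 12.0 | 9.1 |
| autumn | 25.0 | 18.9 |
| autumn | 40.0 | 25.5 |
| autumn | 50.0 | 25.3 |
| autumn | 60.0 | 22.4 |

(each reading ± 0.5 percentage points)

- "hardly changes" means that all values lie within two and a half points (for a concentration: within two and a half percent of the largest)

* amount of complex with one exchanged at the end, in percent of the starting complex charged for cedar, oak, maple, larch, ash, in this order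
* how the row runs (falls all the way / rises, then falls / hardly changes / rises all the way / falls, then rises)

Complex with one exchanged is made from starting complex and used up further. In the autumn run the readings top out between 40.0 min and 50.0 min, while in the dawn run they are still rising at 60.0 min. At 12.0 min the autumn reading is 2.68 times the dawn reading, for 3.26 times the [incoming ligand], so I take the pace as roughly proportional to [incoming ligand] and read the clock as [incoming ligand] times the mean age of the portions.

Reading the autumn top midway between those two times, within the scatter of the readings, I get a mean age of 30.0 min there, and at the asked time the mean age is 45.0 min. The equal-clock concentration, the [incoming ligand] that brings the clock to its autumn top value at the asked time, is therefore 50.0 mM. Oak lies below it and maple above it, so my reckoning expects the row to rise, then fall, with its top between those two flasks.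

The forecast gives 23%, 28%, 21.5%, 10% and 1%, a row that rises, then falls, and says of the intermediate, "At high ligand it has been consumed".

The flasks give 24.0%, 28.6%, 22.1%, 8.37% and 0.602%, a row that rises, then falls, turning at 40 mM, lower than the equal-clock 50.0 mM.

    starting complex + incoming ligand ⇌ leaving ligand + complex with one exchanged (K = 3.40, k = 0.0110 /M/s)
    complex with one exchanged + incoming ligand ⇌ leaving ligand + complex with two exchanged (K = 0.400, k = 0.00800 /M/s)
    complex with two exchanged + incoming ligand ⇌ leaving ligand + complex with three exchanged (K = 39.0, k = 0.0340 /M/s)
    complex with one exchanged + incoming ligand → over-reaction product (k = 0.00810 /M/s)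

In cedar as charged, starting complex has a forward half-life of 0.88 h, while complex with one exchanged has 1.2 h by its forward second exchange and 1.2 h into over-reaction product, together 0.600 h, shorter than its entry, with about half of its forward exits going each way. In larch, at 3.00 times 50.0 mM, the reckoning puts the top of the clock at a mean age of 15.0 min, shorter than the 45.0 min at the asked time, and complex with one exchanged goes from 15.5% at 0.500 h to 8.37% at 1.00 h.

(Readings and results stem from a simulated flask for substances that don't exist; the scatter is artificial.)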